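5 questions stand below, and I meet them with one ratio.

| flask | starting material | free catalyst | temperature | remark | time |
|---|---|---|---|---|---|
| summer | 0.15 M | 0.27 mM | 50 °C | run made earlier |  |
| winter | 0.15 M | 0.42 mM | 72 °C | run made earlier |  |
| south | 0.15 M | 0.19 mM | 40 °C |  | 25 min |
| north | 0.15 M | 0.19 mM |  | at 80 °C until 8.0 min, from then on at 40 °C | 25 min |
| west | 0.15 M | 0.19 mM | 80 °C |  | 25 min |
| south-east | 0.15 M | 0.19 mM | 60 °C |  | 25 min |

| run | time / min | target / % | starting material / % |
|---|---|---|---|
| summer | 1.50 | 16.1 | 79.4 |
| summer | 3.00 | 23.8 | 65.2 |
| summer | 5.00 | 28.7 | 52.7 |
| summer | 10.0 | 30.1 | 34.3 |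
| summer | 20.0 | 20.7 | 21.3 |
| winter | 0.500 | 18.9 | 73.7 |
| winter | 1.50 | 20.1 | 59.2 |
| winter | 3.00 | 17.5 | 47.2 |
| winter | 4.00 | 14.0 | 45.4 |
| winter | 6.00 | 14.0 | 35.5 |

(readings scatter by 1 percentage point)

- percent here means starting material units held: one side product counts as two
- the analysis behind the earlier runs scatters by 1 percentage point, standard deviation
- on the list of suspects stand: starting material + free catalyst <-> catalyst intermediate; catalyst intermediate <-> free catalyst + target; starting material + target -> side product

1. the best flask by amount of target, in percent of the starting material charged; "all alike" if 1.5 percentage points covers them all (south / north / west / south-east / all alike)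
2. amount of target at the end, in percent of the starting material charged, south
3. amount of target at the end, in percent of the starting material charged, north
4. amount of target at the end, in percent of the starting material charged, west
5. amount of target at the end, in percent of the starting material charged, south-east

Watch target over starting material, not target by itself. In the summer run target climbs steeply, to 16.1% within 1.50 min, and the readings top out at 30.1% at 10.0 min. The ratio reads 0.203 at the first reading and 0.878 at 10.0 min; then comes the knee, and it reads 0.972 at 20.0 min. The winter run reaches its knee early, and its last 3 readings average 0.358. I take these late readings, with their scatter, as the balance ratio K, the equilibrium constant between starting material and target. Past the knee in these 2 runs, target stands near K times the starting material, and both sink together.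

In logarithms, K loses one power of ten per 50.7 K. Carried along that line, K is 0.249 at 80 °C and 0.617 at 60 °C. At 40 °C the line gives 1.53, my estimate of the balance ratio in south. So for equal starting material left, I reckon that south can hold 6.14 times the target of west. I put south first and west last, and I expect north to climb after 8.0 min.

The forecast names south, with 30% for south (25% to 35%), 16% for north (11% to 21%), 3% for west (1% to 7%) and 9.5% for south-east (5.5% to 15%). Its ground is “the step is exothermic and cold favours target”.

The flasks give 30.7% in south, 15.6% in north, 2.94% in west and 9.97% in south-east, so south is best, as forecast.

    starting material + free catalyst ⇌ catalyst intermediate (K = 1.30 M⁻¹, k = 310 M⁻¹ min⁻¹, Ea = 55.0 kJ mol⁻¹, ΔH = 1.00 kJ mol⁻¹)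
    catalyst intermediate ⇌ free catalyst + target (K = 1.30 M, k = 6900 min⁻¹, Ea = 71.0 kJ mol⁻¹, ΔH = −44.0 kJ mol⁻¹)
    starting material + target → side product (k = 0.500 M⁻¹ min⁻¹, Ea = 53.0 kJ mol⁻¹)
    (constants at 40 °C)

At the end, north's ratio of target to starting material is 1.12, still below 1.53, with target made 1.62 times as fast as used up, each step taken net. With the reverse step, free catalyst + target to catalyst intermediate, struck out, west ends with 49.6% instead of 2.94%, the largest single effect though not the main reason.

North left until 1.5 h keeps 6.38% of starting material, so 1.53 times that gives 9.76% of target. The computed flask holds 11.2%.

(The runs are calculated on assumed constants.)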